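common to all: pre-initiator 72 µM
- theta: free monomer 16 mM; run made earlier
- gamma: free monomer 52 mM; run made earlier
- green: free monomer 36 mM; time 10 d
- blue: free monomer 12 mM; time 10 d

| run | time / d | monomer in chains / % | free monomer / % |
|---|---|---|---|
| theta | 0.833 | 1.9 | 99.0 |
| theta | 2.50 | 3.1 | 98.1 |
| theta | 5.00 | 17.0 | 83.7 |
| theta | 8.00 | 45.7 | 53.1 |
| gamma | 0.833 | 1.2 | 100.1 |
| gamma | 2.50 | 9.7 | 90.0 |
| gamma | 5.00 | 42.1 | 59.4 |
| gamma | 8.00 | 75.2 | 23.9 |

(scatter of a reading: 1 percentage point)

- the average divides the monomer in chains by the number of chains begun, living and dead together
- steps thought possible: pre-initiator -> initiator; free monomer + initiator -> living end + monomer in chains; free monomer + living end -> monomer in chains + living end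
- the earlier runs do not show the number of chains; that part of a forecast is a guess

- which of the two ends with the longer chains by the average number of monomer units in a chain (chains begun, living or dead) ("neither" if they lie within 10%) (green / blue / neither)
- average number of monomer units in a chain (chains begun, living or dead) at the end, green
- average number of monomer units in a chain (chains begun, living or dead) at the end, blue

- Gamma keeps 59.4% of its free monomer at 5.00 d, less than theta's 83.7%, and I reckon with the fraction left.
- My measure is the log-left, ln(charged/left). Living ends take free monomer at a pseudo-first-order rate, so the log-left is living ends summed over time, times one rate constant.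
- First instants: pre-initiator must pass through initiator before a living end exists, and theta has lost hardly any of its free monomer by 2.50 d.
- Middle: at 5.00 d gamma's log-left reads 2.93 times theta's, for 3.25 times the charge, so in these readings living ends summed up to then roughly follow the free monomer charged.
- End: at 8.00 d the log-left is 0.633 in theta and 1.43 in gamma, which goes as the charge to the power 0.692.
- I keep that power and assume that the log-left grows as the square of time, a factor 1.56, up to 10 d. My log-left is then 1.73 for green and 0.810 for blue.
- The listed steps hold no death of chains, so length is monomer in chains over living ends. If living ends rise alike, length follows the chain yield, monomer in chains per unit of log-left: green 17.1 mM, blue 8.22 mM.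
- So I expect green longer, by a factor 2.08; the readings give me no absolute length.
- The forecast says green, with 760 for green and 300 for blue, a factor 2.53, above mine. It warns: “Chain counts are inferred, not measured”.
- The flask gives green: green 1190, blue 499, a factor 2.38, above my yield ratio.

    pre-initiator → initiator (k = 2.30 × 10⁻⁴ min⁻¹)
    free monomer + initiator → living end + monomer in chains (k = 0.00220 M⁻¹ min⁻¹)
    free monomer + living end → monomer in chains + living end, rate k3*[living end]*[free monomer] (k = 8.80 M⁻¹ min⁻¹)

- The neighbour of green holds 0.029 mM of pre-initiator against 72 µM, and keeps 45% of its free monomer at 10.0 d with 55.0% in chains. Its chain yield is 24.8 mM, 1.45 times the 17.1 mM I reckoned for green. Its length is 1570, 1.32 times green's.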